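**Retrosynthetic overview**
- The benzylic C1–O bond of the target is disconnected first: a catalyst-controlled Markovnikov hydro-oxygenation of the (S,E)-1,3-diarylbut-1-ene installs the oxygen and sets C1.
- The C3–aryl bond of that alkene comes from an enantioselective Ni–H 1,2-hydroarylation of a 1-aryl-1,3-diene with the arylboronic acid, which sets C3.
- The diene comes from 2,4,5-trimethoxybenzaldehyde by allylphosphonate olefination.
- No ring is formed; both trimethoxybenzene rings are bought intact.

Assumption: the SMILES is read as (1R,3S)-1,3-bis(2,4,5-trimethoxyphenyl)butan-1-ol; the ligand antipodes named are those expected by analogy and are checked on the first run, the other antipode being used if the sense is opposite.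

**Route**

Step 1
Reactants: 1 2,4,5-trimethoxybenzaldehyde; 2 diethyl allylphosphonate
Product: 3 1-[(1E)-buta-1,3-dien-1-yl]-2,4,5-trimethoxybenzene
Conditions: 2, n-BuLi, THF, −78 °C; then 1, HMPA, −78 °C → rt
Reagents that add atoms: none
Why: Horner–Wadsworth–Emmons olefination with the lithiated allylphosphonate, whose α-attack on the aryl aldehyde and HMPA-promoted loss of diethyl phosphate give the conjugated (E)-diene; no stereocentre is formed.

Step 2
Reactants: 3 1-[(1E)-buta-1,3-dien-1-yl]-2,4,5-trimethoxybenzene; 4 (2,4,5-trimethoxyphenyl)boronic acid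
Product: 5 1,1'-[(1E,3S)-but-1-ene-1,3-diyl]bis(2,4,5-trimethoxybenzene)
Conditions: Ni(cod)2 (5 mol %), chiral spiro aminophosphine ligand (6 mol %, antipode giving 3S), 4 (1.4 equiv), MeOH/THF, 40 °C
Reagents that add atoms: none
Why: Ni–H-catalysed enantioselective 1,2-(Markovnikov) hydroarylation of a 1-aryl-1,3-diene with an arylboronic acid, in which Ni–H (from the alcohol) inserts the terminal C=C to give a 1-aryl-3-methyl-π-allylnickel, and transmetalation then C–C reductive elimination at the methyl-bearing terminus keeps the (E)-styrene conjugation while the chiral ligand sets C3 as S.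

Step 3
Reactants: 5 1,1'-[(1E,3S)-but-1-ene-1,3-diyl]bis(2,4,5-trimethoxybenzene)
Product: 7 (1R,3S)-1,3-bis(2,4,5-trimethoxyphenyl)butan-1-ol, via TMS ether 6 (not isolated)
Conditions: Cu(OAc)2 (5 mol %), (S)-DTBM-SEGPHOS (5.5 mol %), (MeO)2MeSiH (3 equiv), THF, 40 °C, Me3SiOOSiMe3 (1.5 equiv, syringe pump); then K2CO3 (cat.), MeOH, 0 °C → rt
Reagents that add atoms: bis(trimethylsilyl) peroxide, C[Si](C)(C)OO[Si](C)(C)C
Why: Proposed new method: a CuH-catalysed enantioselective Markovnikov hydro-oxygenation in which L*Cu–H adds across the (E)-styrene (H to C2, Cu to benzylic C1, the face fixed by (S)-DTBM-SEGPHOS over the remote C3 centre), the configurationally defined benzylic copper(I) attacks the O–O bond of the silyl peroxide with retention (formal oxidative addition then C–O reductive elimination) to give TMS ether 6 and L*Cu–OSiMe3, σ-bond metathesis of the latter with the hydrosilane regenerates L*Cu–H, and base-catalysed methanolysis frees the 1R alcohol without ionising the electron-rich benzylic C–O bond; the closest known reaction types are CuH-catalysed asymmetric hydroamination of styrenes with R2N–OBz electrophiles and the retentive oxidation of alkyl-zinc and -copper reagents by silyl peroxides.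

**Compound list**
1 | 2,4,5-trimethoxybenzaldehyde | COc1cc(OC)c(C=O)cc1OC | starting material
2 | diethyl allylphosphonate (diethyl prop-2-en-1-ylphosphonate) | C=CCP(=O)(OCC)OCC | starting material
3 | 1-[(1E)-buta-1,3-dien-1-yl]-2,4,5-trimethoxybenzene | COc1cc(OC)c(/C=C/C=C)cc1OC | intermediate
4 | (2,4,5-trimethoxyphenyl)boronic acid | COc1cc(OC)c(B(O)O)cc1OC | starting material
5 | 1,1'-[(1E,3S)-but-1-ene-1,3-diyl]bis(2,4,5-trimethoxybenzene) | COc1cc(OC)c(/C=C/[C@H](C)c2cc(OC)c(OC)cc2OC)cc1OC | intermediate
6 | {[(1R,3S)-1,3-bis(2,4,5-trimethoxyphenyl)butyl]oxy}trimethylsilane (TMS ether, not isolated) | COc1cc(OC)c([C@H](O[Si](C)(C)C)C[C@H](C)c2cc(OC)c(OC)cc2OC)cc1OC | intermediate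
7 | (1R,3S)-1,3-bis(2,4,5-trimethoxyphenyl)butan-1-ol | COc1cc(OC)c([C@H](O)C[C@H](C)c2cc(OC)c(OC)cc2OC)cc1OC | target

**Totals**
Total step count: 3. Longest linear sequence: 3 steps (1 → 3 → 5 → 7).

**Steps most likely to fail, with fallbacks**

Step 3 (the proposed new hydro-oxygenation) is the riskiest. The peroxide may be reduced by L*Cu–H or may oxidise the phosphine before the hindered, electron-rich internal styrene is hydrocuprated. A single-electron pathway through the stabilised benzylic radical could erode the C1 configuration, and the C3 centre may be mismatched with the ligand. The fallback uses known chemistry and sets out from 5. Copper-catalysed asymmetric Markovnikov hydroboration (CuCl, NaOtBu, (S)-DTBM-SEGPHOS, HBpin, THF, rt to 50 °C) gives 2-[(1R,3S)-1,3-bis(2,4,5-trimethoxyphenyl)butyl]-4,4,5,5-tetramethyl-1,3,2-dioxaborolane F4. Stereoretentive oxidation of the C–B bond (NaBO3·4H2O, THF/H2O, rt) then makes the C1–O bond and comes back to the route at 7. In either variant 7 is worked up under neutral or basic conditions and purified on Et3N-deactivated silica, because the benzylic alcohol ionises easily.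

Step 2 is next. The ortho-methoxy, electron-rich boronic acid 4 may protodeboronate or transmetalate slowly. Ni–H could also over-arylate the product or isomerise the allylic stereocentre into conjugation, and the ee on this ring pattern is untested. The fallback sets out from 1. Wittig methylenation (Ph3PCH3Br, KOtBu, THF, 0 °C) gives 1-ethenyl-2,4,5-trimethoxybenzene F2. Nickel-catalysed asymmetric hydrovinylation ([(allyl)NiBr]2, chiral phosphoramidite, NaBArF, ethylene 1 atm, CH2Cl2, −70 °C) converts F2 into 1-[(2S)-but-3-en-2-yl]-2,4,5-trimethoxybenzene F3. Cross-metathesis of F3 with more F2 (Hoveyda–Grubbs II, benzoquinone, CH2Cl2, 40 °C) gives the (E)-alkene and comes back to the route at 5.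

Step 1 is the least risky. The allyl anion may attack through its γ-carbon, the E/Z ratio may be poor, and the electron-rich diene can oligomerise on handling. The fallback sets out from 1. Addition of allylmagnesium bromide (THF, 0 °C) gives racemic 1-(2,4,5-trimethoxyphenyl)but-3-en-1-ol F1. Mild acid-catalysed E1 dehydration (cat. p-TsOH, BHT, toluene, 60 °C) through the stabilised benzylic cation gives the conjugated (E)-diene and comes back to the route at 3.

**Further compounds**
F1 | step 1 | 1-(2,4,5-trimethoxyphenyl)but-3-en-1-ol (racemic) | COc1cc(OC)c(C(O)CC=C)cc1OC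
F2 | step 2 | 1-ethenyl-2,4,5-trimethoxybenzene | COc1cc(OC)c(C=C)cc1OC
F3 | step 2 | 1-[(2S)-but-3-en-2-yl]-2,4,5-trimethoxybenzene | C=C[C@H](C)c1cc(OC)c(OC)cc1OC
F4 | step 3 | 2-[(1R,3S)-1,3-bis(2,4,5-trimethoxyphenyl)butyl]-4,4,5,5-tetramethyl-1,3,2-dioxaborolane | COc1cc(OC)c([C@H](B3OC(C)(C)C(C)(C)O3)C[C@H](C)c2cc(OC)c(OC)cc2OC)cc1OC
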